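## Retrosynthetic overview

1. The acrylic acid arm comes from a tert-butyl ester, made by Wittig olefination of a C3 aldehyde, itself from MnO2 oxidation of a C3-hydroxymethyl pyran.
2. The pyran ring is formed last, by 6-endo O-cyclisation of a 4-formyl-3-alkynylcyclohex-2-enone; the alkyne is put on by Sonogashira coupling of the enol triflate of a cyclohexane-1,3-dione.
3. The carbocycle is formed first, by Claisen (Dieckmann-type) closure of a methyl ketone onto a methyl ester.
4. The key C7–C8 bond is made by an intermolecular, catalyst-controlled Mukaiyama aldol of a succinate-derived silyl ketene thioacetal (C1 as acetal, C4a as ester) with butane-2,3-dione; this sets both core stereocentres.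
5. The side-chain ester is installed by Mitsunobu inversion with (2R,4S)-4-methylhexan-2-ol, made from (S)-1-bromo-2-methylbutane by Grignard addition and lipase resolution.

Assumption: positions are labelled with the isochromene numbering of the target (O2, C1, C3, C4, C4a, C5–C8, C8a); the target is (7R,8R) in the core and (2S,4S) in the ester alcohol.

## Route

Step 1
Reactants: 1 (S)-1-bromo-2-methylbutane; 2 acetaldehyde
Product: 4 (2RS,4S)-4-methylhexan-2-ol, via Grignard reagent 3 (not isolated)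
Conditions: Mg, THF, rt; then 2, −20 °C; 1 M HCl work-up
Reagents that add atoms: none
Why: Grignard addition of a primary alkylmagnesium bromide to an aldehyde; the C4 centre is carried over from 1 and the new C2 carbinol forms about 1:1, to be sorted in step 2.

Step 2
Reactants: 4 (2RS,4S)-4-methylhexan-2-ol
Product: 5 (2R,4S)-4-methylhexan-2-yl acetate
Conditions: Novozym 435 (immobilised Candida antarctica lipase B), vinyl acetate, hexane, rt, stopped at about 45% conversion
Reagents that add atoms: vinyl acetate CC(=O)OC=C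
Why: Lipase-catalysed kinetic resolution by transesterification; the enzyme acylates the (2R)-carbinol much faster (methyl versus larger alkyl, Kazlauskas rule), giving the (2R,4S)-acetate and leaving the (2S,4S)-alcohol unreacted.

Step 3
Reactants: 5 (2R,4S)-4-methylhexan-2-yl acetate
Product: 6 (2R,4S)-4-methylhexan-2-ol
Conditions: K2CO3 (cat.), MeOH, rt
Reagents that add atoms: none
Why: Base-catalysed transesterification (methanolysis) cleaves the acyl–oxygen bond, so both stereocentres are untouched.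

Step 4
Reactants: 7 methyl 3,3-dimethoxypropanoate; 8 benzyl 2-bromoacetate
Product: 10 4-benzyl 1-methyl 2-(dimethoxymethyl)butanedioate (racemic), via lithium enolate 9 (not isolated)
Conditions: LiN(iPr)2, THF, −78 °C; then 8, −78 to −40 °C
Reagents that add atoms: none
Why: Ester enolate alkylation (SN2) with an activated α-bromo ester, faster at −78 °C than β-methoxide loss; the new centre (future C8a) is racemic and becomes sp2 in step 14.

Step 5
Reactants: 10 4-benzyl 1-methyl 2-(dimethoxymethyl)butanedioate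
Product: 11 3-(dimethoxymethyl)-4-methoxy-4-oxobutanoic acid (racemic)
Conditions: H2 (1 atm), 10% Pd/C, EtOAc, rt
Reagents that add atoms: none
Why: Hydrogenolysis of the benzyl ester frees one carboxyl group while the methyl ester and the acetal are inert.

Step 6
Reactants: 11 3-(dimethoxymethyl)-4-methoxy-4-oxobutanoic acid
Product: 12 methyl 4-(tert-butylsulfanyl)-2-(dimethoxymethyl)-4-oxobutanoate (racemic)
Conditions: 2-methylpropane-2-thiol, DCC, DMAP (cat.), CH2Cl2, 0 °C to rt
Reagents that add atoms: 2-methylpropane-2-thiol CC(C)(C)S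
Why: Steglich thioesterification under neutral conditions that leave the acetal alone.

Step 7
Reactants: 12 methyl 4-(tert-butylsulfanyl)-2-(dimethoxymethyl)-4-oxobutanoate
Product: 14 methyl (Z)-4-(tert-butylsulfanyl)-2-(dimethoxymethyl)-4-(trimethylsilyloxy)but-3-enoate (racemic at C2), via lithium enolate 13 (not isolated)
Conditions: LiN(iPr)2, THF, −78 °C; then Me3SiCl, −78 °C to rt
Reagents that add atoms: chlorotrimethylsilane C[Si](C)(C)Cl
Why: Kinetic enolisation at the thioester CH2 (more acidic and less hindered than the ester methine) followed by O-silylation gives the silyl ketene thioacetal; its geometry does not matter in step 8.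

Step 8
Reactants: 14 methyl (Z)-4-(tert-butylsulfanyl)-2-(dimethoxymethyl)-4-(trimethylsilyloxy)but-3-enoate; 15 butane-2,3-dione
Product: 16 methyl (3R,4R)-3-[(tert-butylsulfanyl)carbonyl]-2-(dimethoxymethyl)-4-methyl-5-oxo-4-(trimethylsilyloxy)hexanoate (both C2 epimers)
Conditions: [Cu((R,R)-tBu-box)](OTf)2 (10 mol%; tBu-box = 2,2'-(propane-2,2-diyl)bis(4-tert-butyl-4,5-dihydro-1,3-oxazole)), THF, −78 °C; filtration through Et3N-deactivated silica
Reagents that add atoms: none
Why: Catalytic enantioselective Mukaiyama aldol: the 1,2-diketone chelates the square-planar divalent copper–bis(oxazoline) complex, the (R,R) ligand leaves the re face open so C7 forms as (R), the open transition state gives the syn adduct from either enolsilane geometry so C8 is (R), and silyl transfer delivers the tertiary silyl ether directly.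

Step 9
Reactants: 16 methyl (3R,4R)-3-[(tert-butylsulfanyl)carbonyl]-2-(dimethoxymethyl)-4-methyl-5-oxo-4-(trimethylsilyloxy)hexanoate
Product: 17 (2R,3R)-2-(1,1-dimethoxy-3-methoxy-3-oxopropan-2-yl)-3-methyl-4-oxo-3-(trimethylsilyloxy)pentanoic acid
Conditions: AgNO3 (3 equiv), 2,6-lutidine, THF/H2O 4:1, rt to 40 °C, dark
Reagents that add atoms: water O
Why: Thiophile-assisted thioester hydrolysis at near-neutral pH, which spares the methyl ester, the acetal, the hindered tertiary silyl ether and the C8 configuration.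

Step 10
Reactants: 17 (2R,3R)-2-(1,1-dimethoxy-3-methoxy-3-oxopropan-2-yl)-3-methyl-4-oxo-3-(trimethylsilyloxy)pentanoic acid; 6 (2R,4S)-4-methylhexan-2-ol
Product: 18 methyl (3R,4R)-2-(dimethoxymethyl)-4-methyl-3-{[(2S,4S)-4-methylhexan-2-yl]oxycarbonyl}-5-oxo-4-(trimethylsilyloxy)hexanoate
Conditions: PPh3, DIAD, THF, 0 °C to rt
Reagents that add atoms: none
Why: Mitsunobu esterification, in which the hindered carboxylate only has to act as nucleophile at the activated carbinol carbon; SN2 inversion turns (2R) into the required (2S) ester centre.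

Step 11
Reactants: 18 methyl (3R,4R)-2-(dimethoxymethyl)-4-methyl-3-{[(2S,4S)-4-methylhexan-2-yl]oxycarbonyl}-5-oxo-4-(trimethylsilyloxy)hexanoate
Product: 20 (2S,4S)-4-methylhexan-2-yl (1R,2R)-6-(dimethoxymethyl)-2-methyl-3,5-dioxo-2-(trimethylsilyloxy)cyclohexane-1-carboxylate (mainly enol form), via lithium enolate 19 (not isolated)
Conditions: LiN(SiMe3)2 (2.2 equiv), THF, −78 to 0 °C; AcOH quench
Reagents that add atoms: none
Why: Intramolecular Claisen (Dieckmann-type) condensation: the only possible ketone enolate (the methyl side, since C7 is quaternary) acylates the methyl ester in a six-membered closure, the five-membered alternative onto the hindered secondary ester is disfavoured, and the diketonate is the thermodynamic sink; C7 and C8 are not touched.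

Step 12
Reactants: 20 (2S,4S)-4-methylhexan-2-yl (1R,2R)-6-(dimethoxymethyl)-2-methyl-3,5-dioxo-2-(trimethylsilyloxy)cyclohexane-1-carboxylate
Product: 21 (2S,4S)-4-methylhexan-2-yl (1R,2R)-6-(dimethoxymethyl)-2-methyl-3-oxo-5-(trifluoromethanesulfonyloxy)-2-(trimethylsilyloxy)cyclohex-4-ene-1-carboxylate
Conditions: Tf2O (1.1 equiv), pyridine, CH2Cl2, −78 to −20 °C
Reagents that add atoms: trifluoromethanesulfonic anhydride O=S(=O)(OS(=O)(=O)C(F)(F)F)C(F)(F)F
Why: O-sulfonylation of the vinylogous acid at the less hindered oxygen (on C4a), away from the quaternary C7 with its silyloxy group, leaving the C6 ketone in place; any regioisomer is removed by chromatography.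

Step 13
Reactants: 21 (2S,4S)-4-methylhexan-2-yl (1R,2R)-6-(dimethoxymethyl)-2-methyl-3-oxo-5-(trifluoromethanesulfonyloxy)-2-(trimethylsilyloxy)cyclohex-4-ene-1-carboxylate; 22 prop-2-yn-1-ol
Product: 23 (2S,4S)-4-methylhexan-2-yl (1R,2R)-6-(dimethoxymethyl)-5-(3-hydroxyprop-1-yn-1-yl)-2-methyl-3-oxo-2-(trimethylsilyloxy)cyclohex-4-ene-1-carboxylate
Conditions: Pd(PPh3)2Cl2 (5 mol%), CuI (10 mol%), Et3N, THF, rt
Reagents that add atoms: none
Why: Sonogashira coupling: zerovalent palladium inserts readily into the electron-poor vinyl triflate and couples with the copper acetylide at room temperature, setting the C4a–C4 bond.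

Step 14
Reactants: 23 (2S,4S)-4-methylhexan-2-yl (1R,2R)-6-(dimethoxymethyl)-5-(3-hydroxyprop-1-yn-1-yl)-2-methyl-3-oxo-2-(trimethylsilyloxy)cyclohex-4-ene-1-carboxylate
Product: 25 (2S,4S)-4-methylhexan-2-yl (7R,8R)-7-hydroxy-3-(hydroxymethyl)-7-methyl-6-oxo-7,8-dihydro-6H-isochromene-8-carboxylate, via formyl enynone 24 (not isolated)
Conditions: TsOH·H2O (0.3 equiv), acetone/H2O 10:1, rt; then AgOTf (5 mol%), CH2Cl2, rt
Reagents that add atoms: water O
Why: Acetal and silyl ether hydrolysis, then silver-catalysed 6-endo-dig cycloisomerisation: the formyl (enol) oxygen adds to the alkyne terminus, which is the 1,6-acceptor position of the ynenone, and loss of the C8a proton gives the conjugated pyran, so the C8a epimers converge.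

Step 15
Reactants: 25 (2S,4S)-4-methylhexan-2-yl (7R,8R)-7-hydroxy-3-(hydroxymethyl)-7-methyl-6-oxo-7,8-dihydro-6H-isochromene-8-carboxylate
Product: 26 (2S,4S)-4-methylhexan-2-yl (7R,8R)-3-formyl-7-hydroxy-7-methyl-6-oxo-7,8-dihydro-6H-isochromene-8-carboxylate
Conditions: MnO2 (activated, excess), CH2Cl2, rt
Reagents that add atoms: none
Why: MnO2 oxidation is selective for the allylic primary alcohol; the tertiary alcohol cannot be oxidised.

Step 16
Reactants: 26 (2S,4S)-4-methylhexan-2-yl (7R,8R)-3-formyl-7-hydroxy-7-methyl-6-oxo-7,8-dihydro-6H-isochromene-8-carboxylate; 27 tert-butyl 2-(triphenyl-λ5-phosphanylidene)acetate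
Product: 28 (2S,4S)-4-methylhexan-2-yl (7R,8R)-3-[(E)-3-tert-butoxy-3-oxoprop-1-en-1-yl]-7-hydroxy-7-methyl-6-oxo-7,8-dihydro-6H-isochromene-8-carboxylate
Conditions: toluene, 50 °C
Reagents that add atoms: none
Why: Wittig olefination with a stabilised ylide gives the (E)-alkene and reacts only with the aldehyde; the neutral conditions do not epimerise C8.

Step 17
Reactants: 28 (2S,4S)-4-methylhexan-2-yl (7R,8R)-3-[(E)-3-tert-butoxy-3-oxoprop-1-en-1-yl]-7-hydroxy-7-methyl-6-oxo-7,8-dihydro-6H-isochromene-8-carboxylate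
Product: 29 (E)-3-[(7R,8R)-7-hydroxy-7-methyl-8-{[(2S,4S)-4-methylhexan-2-yl]oxycarbonyl}-6-oxo-7,8-dihydro-6H-isochromen-3-yl]prop-2-enoic acid (target)
Conditions: TFA/CH2Cl2 1:4, 0 °C to rt
Reagents that add atoms: none
Why: Acidolysis of the tert-butyl ester (loss of the tert-butyl cation as isobutene) frees the acid while the secondary alkyl ester and both stereocentres are unaffected.

## Compound list

1 | (S)-1-bromo-2-methylbutane | CC[C@H](C)CBr | starting material
2 | acetaldehyde | CC=O | starting material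
3 | (S)-(2-methylbutyl)magnesium bromide | CC[C@H](C)C[Mg]Br | intermediate
4 | (2RS,4S)-4-methylhexan-2-ol | CC[C@H](C)CC(C)O | intermediate
5 | (2R,4S)-4-methylhexan-2-yl acetate | CC[C@H](C)C[C@@H](C)OC(C)=O | intermediate
6 | (2R,4S)-4-methylhexan-2-ol | CC[C@H](C)C[C@@H](C)O | intermediate
7 | methyl 3,3-dimethoxypropanoate | COC(OC)CC(=O)OC | starting material
8 | benzyl 2-bromoacetate | O=C(CBr)OCc1ccccc1 | starting material
9 | lithium enolate of 7 | COC(OC)C=C(OC)[O-].[Li+] | intermediate
10 | 4-benzyl 1-methyl 2-(dimethoxymethyl)butanedioate (racemic) | COC(OC)C(CC(=O)OCc1ccccc1)C(=O)OC | intermediate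
11 | 3-(dimethoxymethyl)-4-methoxy-4-oxobutanoic acid (racemic) | COC(OC)C(CC(=O)O)C(=O)OC | intermediate
12 | methyl 4-(tert-butylsulfanyl)-2-(dimethoxymethyl)-4-oxobutanoate (racemic) | COC(OC)C(CC(=O)SC(C)(C)C)C(=O)OC | intermediate
13 | lithium thioester enolate of 12 | COC(OC)C(/C=C(/[O-])SC(C)(C)C)C(=O)OC.[Li+] | intermediate
14 | methyl (Z)-4-(tert-butylsulfanyl)-2-(dimethoxymethyl)-4-(trimethylsilyloxy)but-3-enoate (racemic at C2) | COC(OC)C(/C=C(/O[Si](C)(C)C)SC(C)(C)C)C(=O)OC | intermediate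
15 | butane-2,3-dione | CC(=O)C(C)=O | starting material
16 | methyl (3R,4R)-3-[(tert-butylsulfanyl)carbonyl]-2-(dimethoxymethyl)-4-methyl-5-oxo-4-(trimethylsilyloxy)hexanoate (both C2 epimers) | COC(=O)C(C(OC)OC)[C@@H](C(=O)SC(C)(C)C)[C@@](C)(O[Si](C)(C)C)C(C)=O | intermediate
17 | (2R,3R)-2-(1,1-dimethoxy-3-methoxy-3-oxopropan-2-yl)-3-methyl-4-oxo-3-(trimethylsilyloxy)pentanoic acid | COC(=O)C(C(OC)OC)[C@@H](C(=O)O)[C@@](C)(O[Si](C)(C)C)C(C)=O | intermediate
18 | methyl (3R,4R)-2-(dimethoxymethyl)-4-methyl-3-{[(2S,4S)-4-methylhexan-2-yl]oxycarbonyl}-5-oxo-4-(trimethylsilyloxy)hexanoate | COC(=O)C(C(OC)OC)[C@@H](C(=O)O[C@@H](C)C[C@@H](C)CC)[C@@](C)(O[Si](C)(C)C)C(C)=O | intermediate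
19 | lithium methyl-ketone enolate of 18 | COC(=O)C(C(OC)OC)[C@@H](C(=O)O[C@@H](C)C[C@@H](C)CC)[C@@](C)(O[Si](C)(C)C)C(=C)[O-].[Li+] | intermediate
20 | (2S,4S)-4-methylhexan-2-yl (1R,2R)-6-(dimethoxymethyl)-2-methyl-3,5-dioxo-2-(trimethylsilyloxy)cyclohexane-1-carboxylate | O=C1CC(=O)C(C(OC)OC)[C@@H](C(=O)O[C@@H](C)C[C@@H](C)CC)[C@@]1(C)O[Si](C)(C)C | intermediate
21 | (2S,4S)-4-methylhexan-2-yl (1R,2R)-6-(dimethoxymethyl)-2-methyl-3-oxo-5-(trifluoromethanesulfonyloxy)-2-(trimethylsilyloxy)cyclohex-4-ene-1-carboxylate | O=C1C=C(OS(=O)(=O)C(F)(F)F)C(C(OC)OC)[C@@H](C(=O)O[C@@H](C)C[C@@H](C)CC)[C@@]1(C)O[Si](C)(C)C | intermediate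
22 | prop-2-yn-1-ol | C#CCO | starting material
23 | (2S,4S)-4-methylhexan-2-yl (1R,2R)-6-(dimethoxymethyl)-5-(3-hydroxyprop-1-yn-1-yl)-2-methyl-3-oxo-2-(trimethylsilyloxy)cyclohex-4-ene-1-carboxylate | O=C1C=C(C#CCO)C(C(OC)OC)[C@@H](C(=O)O[C@@H](C)C[C@@H](C)CC)[C@@]1(C)O[Si](C)(C)C | intermediate
24 | (2S,4S)-4-methylhexan-2-yl (1R,2R)-6-formyl-2-hydroxy-5-(3-hydroxyprop-1-yn-1-yl)-2-methyl-3-oxocyclohex-4-ene-1-carboxylate | O=C1C=C(C#CCO)C(C=O)[C@@H](C(=O)O[C@@H](C)C[C@@H](C)CC)[C@@]1(C)O | intermediate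
25 | (2S,4S)-4-methylhexan-2-yl (7R,8R)-7-hydroxy-3-(hydroxymethyl)-7-methyl-6-oxo-7,8-dihydro-6H-isochromene-8-carboxylate | CC[C@H](C)C[C@H](C)OC(=O)[C@@H]1C2=COC(CO)=CC2=CC(=O)[C@]1(C)O | intermediate
26 | (2S,4S)-4-methylhexan-2-yl (7R,8R)-3-formyl-7-hydroxy-7-methyl-6-oxo-7,8-dihydro-6H-isochromene-8-carboxylate | CC[C@H](C)C[C@H](C)OC(=O)[C@@H]1C2=COC(C=O)=CC2=CC(=O)[C@]1(C)O | intermediate
27 | tert-butyl 2-(triphenyl-λ5-phosphanylidene)acetate | CC(C)(C)OC(=O)C=P(c1ccccc1)(c1ccccc1)c1ccccc1 | starting material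
28 | (2S,4S)-4-methylhexan-2-yl (7R,8R)-3-[(E)-3-tert-butoxy-3-oxoprop-1-en-1-yl]-7-hydroxy-7-methyl-6-oxo-7,8-dihydro-6H-isochromene-8-carboxylate | CC[C@H](C)C[C@H](C)OC(=O)[C@@H]1C2=COC(/C=C/C(=O)OC(C)(C)C)=CC2=CC(=O)[C@]1(C)O | intermediate
29 | (E)-3-[(7R,8R)-7-hydroxy-7-methyl-8-{[(2S,4S)-4-methylhexan-2-yl]oxycarbonyl}-6-oxo-7,8-dihydro-6H-isochromen-3-yl]prop-2-enoic acid | CC[C@H](C)C[C@H](C)OC(=O)[C@@H]1C2=COC(/C=C/C(=O)O)=CC2=CC(=O)[C@]1(C)O | target

## Step count and risks

Total steps: 17. Longest linear sequence: 14 (steps 4 to 17, from 7); the alcohol branch (steps 1 to 3) joins at step 10.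

Three steps most likely to fail:

Step 8 (aldol stereocontrol with a branched, functionalised enolsilane). Fallback, setting out from 14 and 15 and coming back at 18: give up catalyst control and resolve through the chiral ester alcohol. The same Mukaiyama aldol is run with Cu(OTf)2 and the achiral ligand 2,2'-(propane-2,2-diyl)bis(4,4-dimethyl-4,5-dihydro-1,3-oxazole). This gives the syn adduct as a racemate, that is 16 together with its mirror-image adduct methyl (3S,4S)-3-[(tert-butylsulfanyl)carbonyl]-2-(dimethoxymethyl)-4-methyl-5-oxo-4-(trimethylsilyloxy)hexanoate F1. The pair is hydrolysed as in step 9 to 17 and the enantiomeric acid (2S,3S)-2-(1,1-dimethoxy-3-methoxy-3-oxopropan-2-yl)-3-methyl-4-oxo-3-(trimethylsilyloxy)pentanoic acid F2. Mitsunobu coupling with enantiopure 6 as in step 10 then gives 18 and the diastereomeric ester methyl (3S,4S)-2-(dimethoxymethyl)-4-methyl-3-{[(2S,4S)-4-methylhexan-2-yl]oxycarbonyl}-5-oxo-4-(trimethylsilyloxy)hexanoate F3. These two are diastereomers and are separated by chromatography; 18 continues at step 11.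

Step 9 (hydrolysis of a very hindered tert-butyl thioester next to a silyl ether). Fallback, setting out from 16 and coming back at 18: skip the free acid and form the acyl–oxygen bond directly. Thioester 16 is activated with AgO2CCF3 (Na2HPO4 buffer, toluene, rt to 40 °C) in the presence of (2S,4S)-4-methylhexan-2-ol F4, the alcohol left unacylated in step 2. Alcoholysis proceeds with retention at the carbinol centre and gives 18 in one operation, replacing steps 9 and 10.

Step 14 (6-endo versus 5-exo closure of the formyl enynone). Fallback, setting out from 23 and coming back at 25: replace alkyne activation by a 1,5-dicarbonyl condensation. Pyrrolidine is added to 23 in MeOH at rt; 1,6-conjugate addition at the alkyne terminus gives the dienaminone (2S,4S)-4-methylhexan-2-yl (1R,2R)-6-(dimethoxymethyl)-5-[3-hydroxy-2-(pyrrolidin-1-yl)prop-1-en-1-yl]-2-methyl-3-oxo-2-(trimethylsilyloxy)cyclohex-4-ene-1-carboxylate F5 (E/Z mixture), which fixes the oxygen-accepting carbon as C3. Treatment with TsOH·H2O in acetone/H2O then cleaves the acetal and the silyl ether; the formyl (enol) oxygen adds to the iminium carbon and pyrrolidine is expelled, giving 25.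

## Further compounds

F1 | step 8 | methyl (3S,4S)-3-[(tert-butylsulfanyl)carbonyl]-2-(dimethoxymethyl)-4-methyl-5-oxo-4-(trimethylsilyloxy)hexanoate | COC(=O)C(C(OC)OC)[C@H](C(=O)SC(C)(C)C)[C@](C)(O[Si](C)(C)C)C(C)=O
F2 | step 8 | (2S,3S)-2-(1,1-dimethoxy-3-methoxy-3-oxopropan-2-yl)-3-methyl-4-oxo-3-(trimethylsilyloxy)pentanoic acid | COC(=O)C(C(OC)OC)[C@H](C(=O)O)[C@](C)(O[Si](C)(C)C)C(C)=O
F3 | step 8 | methyl (3S,4S)-2-(dimethoxymethyl)-4-methyl-3-{[(2S,4S)-4-methylhexan-2-yl]oxycarbonyl}-5-oxo-4-(trimethylsilyloxy)hexanoate | COC(=O)C(C(OC)OC)[C@H](C(=O)O[C@@H](C)C[C@@H](C)CC)[C@](C)(O[Si](C)(C)C)C(C)=O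
F4 | step 9 | (2S,4S)-4-methylhexan-2-ol | CC[C@H](C)C[C@H](C)O
F5 | step 14 | (2S,4S)-4-methylhexan-2-yl (1R,2R)-6-(dimethoxymethyl)-5-[3-hydroxy-2-(pyrrolidin-1-yl)prop-1-en-1-yl]-2-methyl-3-oxo-2-(trimethylsilyloxy)cyclohex-4-ene-1-carboxylate (E/Z mixture) | O=C1C=C(C=C(CO)N2CCCC2)C(C(OC)OC)[C@@H](C(=O)O[C@@H](C)C[C@@H](C)CC)[C@@]1(C)O[Si](C)(C)C
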